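Assumption: the target has no stereocentre, and its diaryl ether axis is too weakly hindered to be resolved. It is therefore achiral, and there is no enantiomer to select or control.

**Retrosynthetic overview**
1. The only strategic bond is the diaryl ether C–O bond between the ring A oxygen and C1' of ring B.
2. This bond is made by adding o-bromanil (1) across the C4–H bond of m-dibromobenzene (2), through biradical (3), to give the target (4). Compound 1 supplies ring A with both oxygens and four bromines. Compound 2 supplies ring B with its two bromines.
3. The formula of 1 plus 2 equals that of 4, so no protecting group, separate redox step or bromination is needed.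
4. No ring is formed. Both six-membered rings are bought intact.

**Step 1**
Reactants: 1 o-bromanil (3,4,5,6-tetrabromocyclohexa-3,5-diene-1,2-dione) + 2 m-dibromobenzene (1,3-dibromobenzene)
Product: 4 target phenol 3,4,5,6-tetrabromo-2-(2,4-dibromophenoxy)phenol, via cyclohexadienyl-aryloxyl biradical 3 (not isolated)
Conditions: hν (455 nm LEDs), 2 (40 equiv)/HFIP 1:1, 0.1 M in 1, N2, 15 °C, 24 h; excess 2 and HFIP distilled off and reused
Reagents that add atoms: none
Why: Proposed new method: this is a redox-neutral, fully atom-economical photochemical C–H aryloxylation in which blue light takes 1 to its strongly electrophilic triplet, the triplet forms a polar exciplex with 2 (ionisation energy about 9 eV, no higher than that of benzene, so the two bromines do not shut down charge transfer), a carbonyl oxygen bonds to C4 of 2 (para to one Br and ortho to the other, the site favoured both in the arene radical cation and in electrophilic substitution, whereas C2 is sterically blocked and C5 is electronically mismatched) to give biradical 3, and, after intersystem crossing that the six heavy bromines accelerate, the very weak ipso C–H (about 25 kcal/mol) passes through a six-membered transition state to the neighbouring semiquinone oxygen (O–H about 80 kcal/mol), which rearomatises both rings and stops the reaction at the mono-ether because 4 has no quinone function left; HFIP raises the oxidising power of excited 1 by hydrogen bonding and offers no abstractable hydrogen, no stereocentre survives, and the closest known reaction types are the photoaddition of simple quinones to benzene that ends in aryloxyphenols and the photochemical 1,4-addition of C–H donors across the O=C–C=O unit of o-quinones.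

**Compound list**
1 | o-bromanil (3,4,5,6-tetrabromo-1,2-benzoquinone) | O=C1C(=O)C(Br)=C(Br)C(Br)=C1Br | starting material
2 | m-dibromobenzene (1,3-dibromobenzene) | Brc1cccc(Br)c1 | starting material
3 | cyclohexadienyl-aryloxyl biradical: former C4 of 2 is an sp3 carbon bearing H and the ring A oxygen (racemic, transient) inside a dibromocyclohexadienyl radical, and ring A is a 3,4,5,6-tetrabromophenoxyl radical | [O]c1c(Br)c(Br)c(Br)c(Br)c1OC1C=C[C](Br)C=C1Br | intermediate
4 | 3,4,5,6-tetrabromo-2-(2,4-dibromophenoxy)phenol | Oc1c(Br)c(Br)c(Br)c(Br)c1Oc1ccc(Br)cc1Br | target

**Total step count:** 1
**Longest linear sequence:** 1

**Steps most likely to fail**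
The route has a single step, so the ranking has one entry.

Step 1 (the proposed new step) could fail in four ways:
- The exciplex may decay without forming a bond, giving a low quantum yield.
- Compound 1 may lose CO under irradiation.
- Oxygen attack may spread over C4 and C5 of 2.
- The product phenol may quench excited 1 late in the run.

The overall addition is downhill by roughly 25 kcal/mol, so any failure would be kinetic rather than thermodynamic.

The fallback sets out from 1 and 2 and comes back at 4. It uses known chemistry: metal-free O-arylation of a bromophenolate by a symmetrical diaryliodonium salt, which is a ligand coupling at trivalent iodine and the standard entry to brominated diphenyl ethers.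
- Compound 1 is reduced with Na2S2O4 in THF/H2O to 3,4,5,6-tetrabromocatechol F1.
- Compound 2 is treated with iodosyl sulfate (IO)2SO4, made from I2 and KIO3 in conc. H2SO4, and then with NaCl. Twofold electrophilic substitution at C4 gives bis(2,4-dibromophenyl)iodonium chloride F2.
- F1 (2 equiv, as its monosodium salt from NaOH) and F2 (1 equiv) are refluxed in H2O/1,4-dioxane. Keeping the iodonium salt limiting holds the reaction at mono-arylation.
- Excess F1 is washed out with aqueous Na2B4O7 as its borate complex, which leaves 4.

**Further compounds**
F1 | step 1 | 3,4,5,6-tetrabromocatechol | Oc1c(O)c(Br)c(Br)c(Br)c1Br
F2 | step 1 | bis(2,4-dibromophenyl)iodonium chloride | [Cl-].Brc1ccc([I+]c2ccc(Br)cc2Br)c(Br)c1
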